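**Retrosynthetic overview**

1. Late stage: the aryl sulfates come from a hydroquinone (unmasked from a 2,5-dimethoxybenzyl group), the C4 methylene from a C4 ketone, the C8 methyl from a C8 ketone, and the C9 arylmethyl group by α′-alkylation of a C6–C7 enone.
2. Key disconnection: ring B of decalin A (bonds C5–C6 and C10–C9) by a chiral-Lewis-acid Diels–Alder reaction of a 2-alkylcyclohex-2-enone with a 2-silyloxypenta-1,3-diene. It rests on the quaternary ring-fusion carbon C5, which carries the two-carbon linker cis to H-10 and sits next to C4, whose exocyclic methylene is a ketone in disguise.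
3. The dienophile comes from a B-alkyl Suzuki coupling of 2-iodocyclohexenone (ring A) with the 9-BBN adduct of a C1′-vinyl decalin B.
4. Decalin B: ring C by an organocatalytic Michael/aldol annulation (sets C4a′), a 1,3-carbonyl transposition, then cuprate methylation and enolate vinylation (C2′, C1′); ring D by McMurry coupling.
5. Order of ring formation: ring C, ring D, then ring B onto the preformed ring A; the arene enters as 2,5-dimethoxybenzyl bromide.

Key step: step 13

**Conventions and assumptions**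

- Decalin A: C4 = C(=CH2), C5 = quaternary ring-fusion carbon, C10 = ring-fusion CH, C9 = C(CH3)(CH2Ar), C8 = CH(CH3), C6/C7 = CH2. Ring A = C1–C5, C10; ring B = C5–C10. α is the face of H-10 and of the C5 linker.
- Decalin B: C1′ (CH3, linker), C2′ (CH–CH3), C4a′ (ring-fusion CH), C5′ (C(CH3)2), C8′=C8a′. Ring C = C1′–C4′, C4a′, C8a′; ring D = C4a′, C5′–C8′, C8a′.
- R′ = 2-[(1R,2S,4aS)-1,2,5,5-tetramethyl-1,2,3,4,4a,5,6,7-octahydronaphthalen-1-yl]ethyl.
- Assumption: the (S)-catalyst named in step 2 delivers the configuration drawn (by the usual enamine-shielding model). If the opposite sense is found, the (R)-catalyst is used. Step 13 is written for the oxazaborolidine enantiomer that gives the configuration drawn.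
- Assumption: the target is drawn as the free bis(hydrogen sulfate) and is delivered in that form by cation exchange. It is best kept cold, since aryl hydrogen sulfates are strong acids.

**Route**

Step 1
Reactants: 1 3-methylbut-2-enal; 2 [2-(1,3-dioxolan-2-yl)ethyl]magnesium bromide
Product: 4 5-(1,3-dioxolan-2-yl)-3,3-dimethylpentanal, via silyl enol ether 3 (not isolated)
Conditions: CuBr·SMe2 (10 mol %), Me3SiCl, THF, −78 °C; then K2CO3, MeOH, 0 °C
Reagents that add atoms: none
Why: Copper-catalysed, Me3SiCl-accelerated conjugate addition of the Grignard reagent to the β,β-disubstituted enal builds the quaternary carbon (later C5′), and methanolysis of the silyl enol ether frees the aldehyde while the dioxolane stays intact.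

Step 2
Reactants: 4 5-(1,3-dioxolan-2-yl)-3,3-dimethylpentanal; 5 pent-1-en-3-one
Product: 7 (4R)-4-[4-(1,3-dioxolan-2-yl)-2-methylbutan-2-yl]-2-methylcyclohex-2-en-1-one, via keto aldehyde 6 (not isolated)
Conditions: (S)-2-[methoxy(diphenyl)methyl]pyrrolidine (10 mol %), ethyl 3,4-dihydroxybenzoate (20 mol %), neat, 4 °C; then KOH (aq), Bu4NOH (cat.), Et2O/THF, reflux
Reagents that add atoms: none
Why: Enamine-catalysed Michael addition to the vinyl ketone followed by intramolecular aldol condensation (organocatalytic Robinson-type annulation); the catalyst shields one face of the (E)-enamine and so sets the ring stereocentre (later C4a′), and only the ethyl-ketone α-carbon can close a six-membered ring onto the aldehyde.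

Step 3
Reactants: 7 4-substituted 2-methylcyclohexenone
Product: 8 2,3-epoxy ketone of 7
Conditions: H2O2 (30 %), NaOH, MeOH, 0 °C
Reagents that add atoms: hydrogen peroxide, OO
Why: Weitz–Scheffer nucleophilic epoxidation of the enone; the peroxide should add anti to the bulky C4 substituent, but the epoxide configuration is lost again in step 4.

Step 4
Reactants: 8 epoxy ketone
Product: 9 (6S)-6-[4-(1,3-dioxolan-2-yl)-2-methylbutan-2-yl]-2-methylcyclohex-2-en-1-ol
Conditions: N2H4·H2O, AcOH (cat.), MeOH, rt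
Reagents that add atoms: none
Why: Wharton reaction: the epoxy hydrazone fragments with loss of nitrogen to the transposed allylic alcohol, which moves the oxygen to the carbon next to the stereocentre.

Step 5
Reactants: 9 allylic alcohol
Product: 10 (6S)-6-[4-(1,3-dioxolan-2-yl)-2-methylbutan-2-yl]-2-methylcyclohex-2-en-1-one
Conditions: Dess–Martin periodinane, NaHCO3, CH2Cl2, rt
Reagents that add atoms: none
Why: Dess–Martin oxidation under buffered, non-enolising conditions completes the 1,3-carbonyl transposition without touching the α-stereocentre.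

Step 6
Reactants: 10 6-substituted 2-methylcyclohexenone
Product: 11 {[(3S,6S)-6-[4-(1,3-dioxolan-2-yl)-2-methylbutan-2-yl]-2,3-dimethylcyclohex-1-en-1-yl]oxy}trimethylsilane
Conditions: Me2CuLi (from MeLi and CuI), Et2O, −78 → −30 °C; then Me3SiCl, Et3N, −78 °C → rt
Reagents that add atoms: lithium dimethylcuprate, [Li+].C[Cu-]C; chlorotrimethylsilane, C[Si](C)(C)Cl
Why: Gilman cuprate 1,4-addition with the bulky C6 substituent pseudoequatorial: axial attack at C3 through the chair-like transition state should place the new methyl group cis to the C6 substituent (C2′ set), and silylation captures the regiodefined enolate.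

Step 7
Reactants: 11 silyl enol ether
Product: 14 (2R,3S,6S)-6-[4-(1,3-dioxolan-2-yl)-2-methylbutan-2-yl]-2-ethenyl-2,3-dimethylcyclohexan-1-one, via lithium enolate 12 (not isolated), via sulfoxide adduct 13 (not isolated)
Conditions: MeLi, THF, 0 °C; PhS(O)CH=CH2, −78 → 0 °C; aq NH4Cl; then toluene, CaCO3, 110 °C
Reagents that add atoms: phenyl vinyl sulfoxide, C=CS(=O)c1ccccc1
Why: The regenerated lithium enolate adds to phenyl vinyl sulfoxide (Michael addition) anti to the adjacent axial C3 methyl group, which fixes the quaternary C1′, and thermal syn-elimination of benzenesulfenic acid unveils the vinyl group (enolate vinylation by the sulfoxide method).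

Step 8
Reactants: 14 vinyl ketone acetal
Product: 15 4-[(1S,3R,4S)-3-ethenyl-3,4-dimethyl-2-oxocyclohexyl]-4-methylpentanal
Conditions: 1 M HCl, THF, rt
Reagents that add atoms: water, O
Why: Acid-catalysed acetal hydrolysis; the hindered α-tert-alkyl ketone should not enolise under these mild conditions, so C4a′ is kept.

Step 9
Reactants: 15 keto aldehyde
Product: 16 (1R,2S,4aS)-1-ethenyl-1,2,5,5-tetramethyl-1,2,3,4,4a,5,6,7-octahydronaphthalene
Conditions: TiCl3(DME)1.5, Zn–Cu, DME, reflux, slow addition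
Reagents that add atoms: none
Why: Intramolecular McMurry coupling of the keto aldehyde by low-valent titanium closes ring D and places the alkene unambiguously at C8′=C8a′ without touching a stereocentre.

Step 10
Reactants: 17 cyclohex-2-en-1-one
Product: 18 2-iodocyclohex-2-en-1-one
Conditions: I2, pyridine, CH2Cl2, 0 °C → rt
Reagents that add atoms: iodine, II
Why: α-Iodination of the enone by conjugate addition of pyridine, iodination of the enolate and elimination (Baylis–Hillman-type mechanism).

Step 11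
Reactants: 16 vinyl decalin B; 18 2-iodocyclohex-2-en-1-one
Product: 20 2-{2-[(1R,2S,4aS)-1,2,5,5-tetramethyl-1,2,3,4,4a,5,6,7-octahydronaphthalen-1-yl]ethyl}cyclohex-2-en-1-one, via alkylborane 19 (not isolated)
Conditions: 9-BBN, THF, rt → 50 °C; then 18, PdCl2(dppf) (5 mol %), AsPh3, Cs2CO3, DMF/THF/H2O, rt
Reagents that add atoms: none
Why: 9-BBN hydroborates only the monosubstituted alkene (anti-Markovnikov), and the B-alkyl Suzuki–Miyaura coupling with the α-iodoenone forms the C(sp3)–C(sp2) bond of the linker.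

Step 12
Reactants: 5 pent-1-en-3-one
Product: 21 tert-butyl(dimethyl){[(3Z)-penta-1,3-dien-3-yl]oxy}silane
Conditions: tBuMe2SiOTf, Et3N, Et2O, 0 °C
Reagents that add atoms: tert-butyldimethylsilyl trifluoromethanesulfonate, CC(C)(C)[Si](C)(C)OS(=O)(=O)C(F)(F)F
Why: Soft enolisation and O-silylation of the ethyl ketone gives the 2-silyloxydiene, expected mainly as the (Z)-enol ether; the (E)-isomer cannot easily reach the s-cis form and should be a spectator in step 13.

Step 13
Reactants: 20 2-alkylcyclohex-2-enone; 21 (Z)-silyloxydiene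
Product: 22 cis-decalone adduct (4-oxo; 5α-R′; 10α-H; 9β-methyl; C7=C8 silyl enol ether)
Conditions: 1-(2-methylphenyl)-3,3-diphenyltetrahydro-1H,3H-pyrrolo[1,2-c][1,3,2]oxazaborole (20 mol %, the enantiomer that delivers 22), AlBr3 (16 mol %), 21 (2.5 equiv), CH2Cl2, −78 → −40 °C; pyridine quench
Reagents that add atoms: none
Why: Proposed new method: the cationic oxazaborolidinium Lewis acid binds the enone carbonyl and lowers its LUMO, so that the CH(CH3) terminus of the diene attacks the β-carbon C10 and the CH2 terminus the α-carbon C5 in an asynchronous [4+2] addition (in the limit a Mukaiyama–Michael addition followed by Michael closure); the closest known reactions are the AlBr3/AlMe3-promoted Diels–Alder reactions of 2-methylcyclohexenone with hindered 2-silyloxydienes and the oxazaborolidinium-catalysed Diels–Alder reactions of unsubstituted cycloalkenones, and the new element is chiral Lewis-acid control on a 2-alkylcyclohexenone. Ring B closes by a suprafacial [4+2] cycloaddition, or in the stepwise limit by a 6-endo-trig Michael addition of the C5 boron enolate to the silyloxonium-activated vinyl group. Because both bonds form on the same face of the ring A alkene, C5 and C10 must be cis; their absolute configuration (linker and H-10 both α) is set by the enone face that the catalyst leaves open, since the stereocentres of decalin B are held away by the flexible two-carbon linker and cannot differentiate the faces. C9 follows from the endo approach and the (Z)-enol ether geometry (methyl β), but it becomes planar again in step 17. The step needs regioselectivity, secured by the silyloxy group on the diene carbon that becomes C8, and facial selectivity, which rests on the catalyst alone.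

Step 14
Reactants: 22 cis-decalone adduct
Product: 23 4β-alcohol of 22
Conditions: LiAlH4, THF, −78 °C
Reagents that add atoms: none
Why: Hydride reduction of the neopentyl ketone (the silyl enol ether is inert); axial attack from the convex α face, anti to the axial C6 methylene on C5, should give the equatorial β-alcohol.

Step 15
Reactants: 23 4β-alcohol
Product: 24 4β-tert-butyldimethylsilyl ether of 23
Conditions: tBuMe2SiOTf, 2,6-lutidine, CH2Cl2, −78 → 0 °C
Reagents that add atoms: tert-butyldimethylsilyl trifluoromethanesulfonate, CC(C)(C)[Si](C)(C)OS(=O)(=O)C(F)(F)F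
Why: Silylation of the hindered secondary alcohol with the silyl triflate; the equatorial β-silyloxy group later holds the cis-decalin in one chair–chair conformer (used in step 20).

Step 16
Reactants: 24 bis-silylated adduct
Product: 25 C6–C7 enone (4β-silyloxy; 8-oxo; 9-methyl)
Conditions: Pd(OAc)2 (1.1 equiv), MeCN, rt
Reagents that add atoms: none
Why: Saegusa–Ito oxidation: the oxa-π-allyl species formed from the silyl enol ether and divalent palladium undergoes β-hydride elimination toward C6, and the resulting enone leaves C9 as the only enolisable position.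

Step 17
Reactants: 25 C6–C7 enone; 26 2,5-dimethoxybenzyl bromide
Product: 28 9α-(2,5-dimethoxybenzyl)-9β-methyl enone, via lithium dienolate 27 (not isolated)
Conditions: LiN(iPr)2, THF, −78 °C; then 26, DMPU, −78 → −20 °C
Reagents that add atoms: none
Why: α′-Deprotonation (C5 is quaternary, so C9–H is the only acidic position) gives one cross-conjugated dienolate whose alkylation creates the C9 quaternary centre; as in A/B-cis 3-keto steroids the bromide is expected on the convex α face (that of H-10 and the linker), reacting through the ring B conformer in which C4 is pseudoaxial and shields the β face.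

Step 18
Reactants: 28 benzylated enone
Product: 29 6,7-dihydro ketone (8-oxo)
Conditions: H2 (1 atm), 5 % Pd/C, EtOAc, rt, stopped after one equivalent
Reagents that add atoms: none
Why: Chemoselective catalytic hydrogenation of the disubstituted enone alkene; the hindered trisubstituted ring D alkene and the arene should stay untouched.

Step 19
Reactants: 29 C8 ketone
Product: 30 8-methylene compound
Conditions: Ph3PCH3Br, KOtBu, toluene, 90 °C
Reagents that add atoms: methyltriphenylphosphonium bromide, C[P+](c1ccccc1)(c1ccccc1)c1ccccc1.[Br-]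
Why: Wittig methylenation of the hindered ketone with excess ylide at elevated temperature; C9 is quaternary, so nothing can epimerise.

Step 20
Reactants: 30 8-methylene compound
Product: 31 8α-methyl compound (8β-H)
Conditions: H2 (1 atm), 10 % Pd/C, EtOAc, rt
Reagents that add atoms: none
Why: Heterogeneous hydrogenation of the 1,1-disubstituted alkene only; the equatorial 4β-silyloxy group should hold the decalin in the conformer with the C9 arylmethyl group axial on the α face, so hydrogen is delivered to the β face of C8 and the methyl group ends up α and equatorial.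

Step 21
Reactants: 31 silyl ether
Product: 32 4β-alcohol
Conditions: Bu4NF, THF, 60 °C
Reagents that add atoms: none
Why: Fluoride-mediated cleavage of the hindered silyl ether.

Step 22
Reactants: 32 4β-alcohol
Product: 33 4-ketone
Conditions: Dess–Martin periodinane, NaHCO3, CH2Cl2, rt
Reagents that add atoms: none
Why: Dess–Martin oxidation of the secondary alcohol; the alkenes and the electron-rich arene are inert.

Step 23
Reactants: 33 4-ketone
Product: 34 4-methylene compound (hydroquinone dimethyl ether of the target core)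
Conditions: Ph3PCH3Br, KOtBu, toluene, 100 °C
Reagents that add atoms: methyltriphenylphosphonium bromide, C[P+](c1ccccc1)(c1ccccc1)c1ccccc1.[Br-]
Why: Wittig methylenation of the neopentyl C4 ketone installs the exocyclic alkene.

Step 24
Reactants: 34 dimethyl ether
Product: 36 hydroquinone, via quinone 35 (not isolated)
Conditions: (NH4)2Ce(NO3)6, MeCN/H2O, 0 °C; then Na2S2O4, EtOAc/H2O, rt
Reagents that add atoms: water, O
Why: Oxidative demethylation of the hydroquinone dimethyl ether to the quinone by tetravalent cerium, then dithionite reduction; the unactivated alkenes should survive the short, cold oxidation.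

Step 25
Reactants: 36 hydroquinone
Product: 38 target bis(hydrogen sulfate) CNP0439949.2, via bis(pyridinium) sulfate 37 (not isolated)
Conditions: SO3·pyridine, pyridine, 45 °C, argon; then sulfonic acid resin (H+ form), MeOH/H2O, 0 °C; freeze-drying
Reagents that add atoms: sulfur trioxide–pyridine complex, O=S(=O)=O.c1ccncc1
Why: O-Sulfation of both phenols with the sulfur trioxide–pyridine complex, then cation exchange to the free acid.

**Compound list**

1 | 3-methylbut-2-enal | CC(C)=CC=O | starting material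
2 | [2-(1,3-dioxolan-2-yl)ethyl]magnesium bromide (THF solution) | Br[Mg]CCC1OCCO1 | starting material
3 | {[5-(1,3-dioxolan-2-yl)-3,3-dimethylpent-1-en-1-yl]oxy}trimethylsilane | C[Si](C)(C)OC=CC(C)(C)CCC1OCCO1 | intermediate (not isolated)
4 | 5-(1,3-dioxolan-2-yl)-3,3-dimethylpentanal | O=CCC(C)(C)CCC1OCCO1 | intermediate
5 | pent-1-en-3-one | CCC(=O)C=C | starting material
6 | (2S)-2-[4-(1,3-dioxolan-2-yl)-2-methylbutan-2-yl]-5-oxoheptanal | O=C[C@@H](CCC(=O)CC)C(C)(C)CCC1OCCO1 | intermediate (not isolated)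
7 | (4R)-4-[4-(1,3-dioxolan-2-yl)-2-methylbutan-2-yl]-2-methylcyclohex-2-en-1-one | CC1=C[C@H](C(C)(C)CCC2OCCO2)CCC1=O | intermediate
8 | 2,3-epoxide of 7 (epoxide carbons undefined; ring stereocentre as in 7) | CC12OC1[C@H](C(C)(C)CCC3OCCO3)CCC2=O | intermediate
9 | (6S)-6-[4-(1,3-dioxolan-2-yl)-2-methylbutan-2-yl]-2-methylcyclohex-2-en-1-ol (carbinol epimers) | CC1=CCC[C@@H](C(C)(C)CCC2OCCO2)C1O | intermediate
10 | (6S)-6-[4-(1,3-dioxolan-2-yl)-2-methylbutan-2-yl]-2-methylcyclohex-2-en-1-one | CC1=CCC[C@@H](C(C)(C)CCC2OCCO2)C1=O | intermediate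
11 | {[(3S,6S)-6-[4-(1,3-dioxolan-2-yl)-2-methylbutan-2-yl]-2,3-dimethylcyclohex-1-en-1-yl]oxy}trimethylsilane | CC1=C(O[Si](C)(C)C)[C@H](C(C)(C)CCC2OCCO2)CC[C@@H]1C | intermediate
12 | lithium enolate corresponding to 11 | CC1=C(O[Li])[C@H](C(C)(C)CCC2OCCO2)CC[C@@H]1C | intermediate (not isolated)
13 | (2R,3S,6S)-6-[4-(1,3-dioxolan-2-yl)-2-methylbutan-2-yl]-2,3-dimethyl-2-[2-(phenylsulfinyl)ethyl]cyclohexan-1-one (sulfur epimers) | O=S(CC[C@@]1(C)C(=O)[C@H](C(C)(C)CCC2OCCO2)CC[C@@H]1C)c1ccccc1 | intermediate (not isolated)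
14 | (2R,3S,6S)-6-[4-(1,3-dioxolan-2-yl)-2-methylbutan-2-yl]-2-ethenyl-2,3-dimethylcyclohexan-1-one | C=C[C@@]1(C)C(=O)[C@H](C(C)(C)CCC2OCCO2)CC[C@@H]1C | intermediate
15 | 4-[(1S,3R,4S)-3-ethenyl-3,4-dimethyl-2-oxocyclohexyl]-4-methylpentanal | C=C[C@@]1(C)C(=O)[C@H](C(C)(C)CCC=O)CC[C@@H]1C | intermediate
16 | (1R,2S,4aS)-1-ethenyl-1,2,5,5-tetramethyl-1,2,3,4,4a,5,6,7-octahydronaphthalene | C=C[C@@]1(C)C2=CCCC(C)(C)[C@@H]2CC[C@@H]1C | intermediate
17 | cyclohex-2-en-1-one | O=C1CCCC=C1 | starting material
18 | 2-iodocyclohex-2-en-1-one | O=C1CCCC=C1I | intermediate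
19 | 9-R′-9-borabicyclo[3.3.1]nonane | B1(CC[C@@]2(C)C3=CCCC(C)(C)[C@@H]3CC[C@@H]2C)C2CCCC1CCC2 | intermediate (not isolated)
20 | 2-{2-[(1R,2S,4aS)-1,2,5,5-tetramethyl-1,2,3,4,4a,5,6,7-octahydronaphthalen-1-yl]ethyl}cyclohex-2-en-1-one | O=C1CCCC=C1CC[C@@]1(C)C2=CCCC(C)(C)[C@@H]2CC[C@@H]1C | intermediate
21 | tert-butyl(dimethyl){[(3Z)-penta-1,3-dien-3-yl]oxy}silane | C=C/C(O[Si](C)(C)C(C)(C)C)=C/C | intermediate
22 | cis-decalone adduct: 4-oxo, 5α-R′, 10α-H, 9β-methyl (9α-H), C7=C8 tert-butyldimethylsilyl enol ether | O=C1CCC[C@H]2[C@]1(CC[C@@]1(C)C3=CCCC(C)(C)[C@@H]3CC[C@@H]1C)CC=C(O[Si](C)(C)C(C)(C)C)[C@H]2C | intermediate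
23 | 4β-alcohol of 22 | O[C@@H]1CCC[C@H]2[C@]1(CC[C@@]1(C)C3=CCCC(C)(C)[C@@H]3CC[C@@H]1C)CC=C(O[Si](C)(C)C(C)(C)C)[C@H]2C | intermediate
24 | 4β-tert-butyldimethylsilyl ether of 23 | CC(C)(C)[Si](C)(C)O[C@@H]1CCC[C@H]2[C@]1(CC[C@@]1(C)C3=CCCC(C)(C)[C@@H]3CC[C@@H]1C)CC=C(O[Si](C)(C)C(C)(C)C)[C@H]2C | intermediate
25 | enone: 4β-silyloxy, 5α-R′, 10α-H, C6=C7, 8-oxo, 9-methyl (C9 configuration inconsequential) | CC(C)(C)[Si](C)(C)O[C@@H]1CCC[C@H]2[C@]1(CC[C@@]1(C)C3=CCCC(C)(C)[C@@H]3CC[C@@H]1C)C=CC(=O)[C@H]2C | intermediate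
26 | 2,5-dimethoxybenzyl bromide | COc1ccc(OC)c(CBr)c1 | starting material
27 | lithium dienolate of 25 (C6=C7, C8(OLi)=C9) | CC(C)(C)[Si](C)(C)O[C@@H]1CCC[C@H]2[C@]1(CC[C@@]1(C)C3=CCCC(C)(C)[C@@H]3CC[C@@H]1C)C=CC(O[Li])=C2C | intermediate (not isolated)
28 | enone with 9α-(2,5-dimethoxybenzyl) and 9β-methyl | CC(C)(C)[Si](C)(C)O[C@@H]1CCC[C@H]2[C@]1(CC[C@@]1(C)C3=CCCC(C)(C)[C@@H]3CC[C@@H]1C)C=CC(=O)[C@]2(C)Cc1cc(OC)ccc1OC | intermediate
29 | 6,7-dihydro derivative of 28 (8-ketone) | CC(C)(C)[Si](C)(C)O[C@@H]1CCC[C@H]2[C@]1(CC[C@@]1(C)C3=CCCC(C)(C)[C@@H]3CC[C@@H]1C)CCC(=O)[C@]2(C)Cc1cc(OC)ccc1OC | intermediate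
30 | 8-methylene compound | CC(C)(C)[Si](C)(C)O[C@@H]1CCC[C@H]2[C@]1(CC[C@@]1(C)C3=CCCC(C)(C)[C@@H]3CC[C@@H]1C)CCC(=C)[C@]2(C)Cc1cc(OC)ccc1OC | intermediate
31 | 8α-methyl compound (8β-H), 4β-silyl ether | CC(C)(C)[Si](C)(C)O[C@@H]1CCC[C@H]2[C@]1(CC[C@@]1(C)C3=CCCC(C)(C)[C@@H]3CC[C@@H]1C)CC[C@H](C)[C@]2(C)Cc1cc(OC)ccc1OC | intermediate
32 | 4β-alcohol from 31 | O[C@@H]1CCC[C@H]2[C@]1(CC[C@@]1(C)C3=CCCC(C)(C)[C@@H]3CC[C@@H]1C)CC[C@H](C)[C@]2(C)Cc1cc(OC)ccc1OC | intermediate
33 | 4-ketone | O=C1CCC[C@H]2[C@]1(CC[C@@]1(C)C3=CCCC(C)(C)[C@@H]3CC[C@@H]1C)CC[C@H](C)[C@]2(C)Cc1cc(OC)ccc1OC | intermediate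
34 | 4-methylene compound, hydroquinone dimethyl ether of the target core | C=C1CCC[C@H]2[C@]1(CC[C@@]1(C)C3=CCCC(C)(C)[C@@H]3CC[C@@H]1C)CC[C@H](C)[C@]2(C)Cc1cc(OC)ccc1OC | intermediate
35 | corresponding 2-substituted 1,4-benzoquinone | C=C1CCC[C@H]2[C@]1(CC[C@@]1(C)C3=CCCC(C)(C)[C@@H]3CC[C@@H]1C)CC[C@H](C)[C@]2(C)CC1=CC(=O)C=CC1=O | intermediate (not isolated)
36 | corresponding hydroquinone | C=C1CCC[C@H]2[C@]1(CC[C@@]1(C)C3=CCCC(C)(C)[C@@H]3CC[C@@H]1C)CC[C@H](C)[C@]2(C)Cc1cc(O)ccc1O | intermediate
37 | bis(pyridinium) salt of the bis(sulfate) | C=C1CCC[C@H]2[C@]1(CC[C@@]1(C)C3=CCCC(C)(C)[C@@H]3CC[C@@H]1C)CC[C@H](C)[C@]2(C)Cc1cc(OS(=O)(=O)[O-])ccc1OS(=O)(=O)[O-].c1cc[nH+]cc1.c1cc[nH+]cc1 | intermediate (not isolated)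
38 | CNP0439949.2, bis(hydrogen sulfate) | C=C1CCC[C@H]2[C@]1(CC[C@@]1(C)C3=CCCC(C)(C)[C@@H]3CC[C@@H]1C)CC[C@H](C)[C@]2(C)Cc1cc(OS(=O)(=O)O)ccc1OS(=O)(=O)O | target

**Step count and risks**

Total step count: 25. Longest linear sequence: 23 steps (steps 1–9, 11, 13–25); steps 10 and 12 are side branches.

Steps most likely to fail:

1. Step 13 (proposed new method). The catalyst may discriminate poorly between the two enone faces, because a 2-alkyl enone lacks the α-C–H that normally organises binding to the oxazaborolidinium ion, or the reaction may stall after the first Michael bond. Fallback with known chemistry: give up catalyst control. Starting from 20 and 21, the cycloaddition is promoted by the achiral mixed Lewis acid AlBr3/AlMe3 (about 5:1, toluene/CH2Cl2, −5 °C), conditions established for 2-methylcyclohexenone and hindered 2-silyloxydienes. This should give 22 together with its ring A/B diastereomer F1 (opposite configuration at C5, C10 and C9) in comparable amounts, since the decalin B stereocentres are remote. The two are separated by preparative HPLC, and the route is rejoined at 22.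

2. Step 17. The benzylic bromide may attack the β face of the dienolate, or both faces, if the conformer with the axial C5 linker reacts. Fallback: introduce the two C9 substituents in the opposite order, so that a β-face preference becomes productive.
   - 26 alkylates the lithium enolate of N-methoxy-N-methylacetamide (LiN(iPr)2, THF, −78 °C) to give the Weinreb amide F2.
   - CH2=CHMgBr converts F2 into 5-(2,5-dimethoxyphenyl)pent-1-en-3-one F3.
   - tBuMe2SiOTf/Et3N gives the (Z)-silyloxydiene F4.
   - F4 and 20 react under the conditions of step 13 to give the adduct F5, which carries the arylmethyl group at C9.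
   - F5 is reduced (LiAlH4) to the 4β-alcohol F6, silylated to F7 and oxidised (Pd(OAc)2) to the enone F8.
   - The lithium dienolate F9 (LiN(iPr)2) is then methylated with iodomethane on the β face, and the route is rejoined at 28.

3. Step 20. Hydrogen may be delivered to the α face of C8 if the conformer with the axial C9 methyl group reacts, or the ring D alkene may be reduced or isomerised on palladium. Fallback: set C8 under thermodynamic control without hydrogenation.
   - Starting from 29, Ph3P=CHOMe (from Ph3PCH2OMe Cl and KN(SiMe3)2, THF) gives the enol ether F10.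
   - Hydrolysis (aq HCl, THF) and equilibration (K2CO3, MeOH) give the 8α-carbaldehyde F11; the formyl group should be equatorial in the conformer fixed by the 4β-silyloxy group.
   - Hydrazine gives the hydrazone F12, and Wolff–Kishner reduction in its room-temperature KOtBu/DMSO form gives 31, where the route is rejoined.

**Further compounds**

F1 | step 13 | ring A/B diastereomer of 22 (5β-R′, 10β-H, 9α-methyl) | O=C1CCC[C@@H]2[C@@]1(CC[C@@]1(C)C3=CCCC(C)(C)[C@@H]3CC[C@@H]1C)CC=C(O[Si](C)(C)C(C)(C)C)[C@@H]2C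
F2 | step 17 | 3-(2,5-dimethoxyphenyl)-N-methoxy-N-methylpropanamide | CON(C)C(=O)CCc1cc(OC)ccc1OC
F3 | step 17 | 5-(2,5-dimethoxyphenyl)pent-1-en-3-one | C=CC(=O)CCc1cc(OC)ccc1OC
F4 | step 17 | tert-butyl{[(3Z)-5-(2,5-dimethoxyphenyl)penta-1,3-dien-3-yl]oxy}dimethylsilane | C=C/C(O[Si](C)(C)C(C)(C)C)=C/Cc1cc(OC)ccc1OC
F5 | step 17 | cis-decalone adduct with 9-(2,5-dimethoxybenzyl) in place of 9-methyl | O=C1CCC[C@H]2[C@]1(CC[C@@]1(C)C3=CCCC(C)(C)[C@@H]3CC[C@@H]1C)CC=C(O[Si](C)(C)C(C)(C)C)[C@H]2Cc1cc(OC)ccc1OC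
F6 | step 17 | 4β-alcohol of F5 | O[C@@H]1CCC[C@H]2[C@]1(CC[C@@]1(C)C3=CCCC(C)(C)[C@@H]3CC[C@@H]1C)CC=C(O[Si](C)(C)C(C)(C)C)[C@H]2Cc1cc(OC)ccc1OC
F7 | step 17 | 4β-tert-butyldimethylsilyl ether of F6 | CC(C)(C)[Si](C)(C)O[C@@H]1CCC[C@H]2[C@]1(CC[C@@]1(C)C3=CCCC(C)(C)[C@@H]3CC[C@@H]1C)CC=C(O[Si](C)(C)C(C)(C)C)[C@H]2Cc1cc(OC)ccc1OC
F8 | step 17 | C6–C7 enone with 9-(2,5-dimethoxybenzyl) and 9-H | CC(C)(C)[Si](C)(C)O[C@@H]1CCC[C@H]2[C@]1(CC[C@@]1(C)C3=CCCC(C)(C)[C@@H]3CC[C@@H]1C)C=CC(=O)[C@H]2Cc1cc(OC)ccc1OC
F9 | step 17 | lithium dienolate of F8 | CC(C)(C)[Si](C)(C)O[C@@H]1CCC[C@H]2[C@]1(CC[C@@]1(C)C3=CCCC(C)(C)[C@@H]3CC[C@@H]1C)C=CC(O[Li])=C2Cc1cc(OC)ccc1OC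
F10 | step 20 | 8-(methoxymethylidene) compound from 29 (E/Z mixture) | CC(C)(C)[Si](C)(C)O[C@@H]1CCC[C@H]2[C@]1(CC[C@@]1(C)C3=CCCC(C)(C)[C@@H]3CC[C@@H]1C)CCC(=COC)[C@]2(C)Cc1cc(OC)ccc1OC
F11 | step 20 | 8α-carbaldehyde | CC(C)(C)[Si](C)(C)O[C@@H]1CCC[C@H]2[C@]1(CC[C@@]1(C)C3=CCCC(C)(C)[C@@H]3CC[C@@H]1C)CC[C@H](C=O)[C@]2(C)Cc1cc(OC)ccc1OC
F12 | step 20 | hydrazone of F11 | CC(C)(C)[Si](C)(C)O[C@@H]1CCC[C@H]2[C@]1(CC[C@@]1(C)C3=CCCC(C)(C)[C@@H]3CC[C@@H]1C)CC[C@H](C=NN)[C@]2(C)Cc1cc(OC)ccc1OC
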